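**Retrosynthetic overview**

1. Target ⇐ one manganese-hydride HAT hydrogenation that turns two ring vinyl bromides into both equatorial CHBr centers; the tertiary carbinol of ring C comes from an OH-directed epoxidation and hydride opening; the side-chain C–C bond comes from a syn aldol between a trans-hydrindan-2-one enolate and an achiral bromodienal, so ring C arrives preformed.
2. Hydrindane ⇐ conjugate hydride addition to a bicyclic bromo-dienone ⇐ key step: palladium-catalysed intramolecular γ-alkenylation of a cyclopentenone dienolate by a tethered 1,1-dibromoalkene, closing the six-membered ring between the methyl-bearing ring-fusion carbon and the bromine-bearing carbon.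
3. Enabling feature: the carbinol carbon of the five-membered ring is 1,3 to the quaternary C–CH3 through the ring-fusion CH. As a cyclopent-2-enone it therefore makes that quaternary carbon the γ-terminus of a dienolate while the ring-fusion carbon stays sp2. The neighbouring CHBr can be carried as C(Br)=CH because the adjacent quaternary carbon steers the later hydrogen delivery.
4. Cyclopentenone ⇐ aldol condensation of a 1,4-diketone (Wacker) ⇐ Grignard opening of a γ-lactone from (R)-citramalic acid, whose stereocenter becomes the C(CH3)OH of the six-membered ring and is the only source of chirality; the C(Br) carbon comes from CBr4.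
5. Ring order: five-membered carbocycle (step 8), six-membered hydrindane ring (step 9), ring C attached intact (step 13).

Key step: step 9

Locants used below (prose only): hydrindane C1 (CH bearing the side chain), C2 (CHOH), C3 (CH2), C4 (ring-fusion C–CH3), C5 (CHBr), C6, C7, C8 (C(CH3)OH), C9 (ring-fusion CH); Ca = CH(OAc); ring C: C1' (C–OH), C2', C3', C4' (CHBr), C5' (C(CH3)2), C6'.

Remark: bromide 6 is used racemic, so 8–12 are mixtures at the methyl-bearing methine; that center is planarised in step 9 and both epimers converge.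

**Route**

Step 1
Reactants: 1 (R)-citramalic acid
Product: 2 2-[(4R)-2,2,4-trimethyl-5-oxo-1,3-dioxolan-4-yl]acetic acid
Conditions: Me2C(OMe)2, TsOH·H2O (cat.), 23 °C
Reagents that add atoms: 2,2-dimethoxypropane COC(C)(C)OC
Why: Acid-catalysed transacetalisation (dioxolanone formation) ties up only the α-hydroxy acid pair in a five-membered ring, leaving the β-carboxylic acid free and the stereocenter untouched.

Step 2
Reactants: 2 2-[(4R)-2,2,4-trimethyl-5-oxo-1,3-dioxolan-4-yl]acetic acid
Product: 4 (3R)-3-hydroxy-3-methyloxolan-2-one, via hydroxyethyl dioxolanone 3 (not isolated)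
Conditions: BH3·SMe2, THF, 0→23 °C; MeOH quench; then TsOH·H2O (cat.), CH2Cl2, 23 °C
Reagents that add atoms: none
Why: Borane reduction is chemoselective for the free carboxylic acid over the dioxolanone, and acid-catalysed translactonisation of the new primary alcohol onto the acetal-activated acyl carbon expels acetone to give the γ-lactone without touching the quaternary carbinol.

Step 3
Reactants: 4 (3R)-3-hydroxy-3-methyloxolan-2-one
Product: 5 (3R)-3-methyl-3-[(triethylsilyl)oxy]oxolan-2-one
Conditions: Et3SiOTf, 2,6-lutidine, CH2Cl2, 0 °C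
Reagents that add atoms: triethylsilyl trifluoromethanesulfonate CC[Si](CC)(CC)OS(=O)(=O)C(F)(F)F
Why: Silyl triflate silylation protects the hindered tertiary alcohol cleanly, and the triethylsilyl ether should survive every later step yet fall to HF·pyridine at the end.

Step 4
Reactants: 5 (3R)-3-methyl-3-[(triethylsilyl)oxy]oxolan-2-one; 6 4-bromopent-1-ene
Product: 8 (3R)-1-hydroxy-3,5-dimethyl-3-[(triethylsilyl)oxy]oct-7-en-4-one (C5 epimer mixture), via pent-4-en-2-ylmagnesium bromide 7 (not isolated)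
Conditions: 6, Mg, THF, 23 °C; then 5, THF, −78→−20 °C; aq NH4Cl
Reagents that add atoms: none
Why: Grignard addition to a lactone should stop at the ring-opened ketone because the tetrahedral alkoxide persists at low temperature and the ketone formed is flanked by a quaternary and a tertiary carbon, while the new methine center is left uncontrolled on purpose.

Step 5
Reactants: 8 (3R)-1-hydroxy-3,5-dimethyl-3-[(triethylsilyl)oxy]oct-7-en-4-one
Product: 9 (3R)-3,5-dimethyl-4-oxo-3-[(triethylsilyl)oxy]oct-7-enal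
Conditions: Dess–Martin periodinane, CH2Cl2, 0→23 °C
Reagents that add atoms: none
Why: Dess–Martin oxidation converts the primary alcohol to the aldehyde under non-basic conditions that avoid β-elimination of the silyloxy group.

Step 6
Reactants: 9 (3R)-3,5-dimethyl-4-oxo-3-[(triethylsilyl)oxy]oct-7-enal
Product: 10 (4R)-1,1-dibromo-4,6-dimethyl-4-[(triethylsilyl)oxy]nona-1,8-dien-5-one
Conditions: CBr4, PPh3, CH2Cl2, 0 °C
Reagents that add atoms: carbon tetrabromide BrC(Br)(Br)Br
Why: Ramirez dibromo-olefination (first stage of the Corey–Fuchs sequence) is selective for the aldehyde over the doubly α-branched ketone and installs the future bromine-bearing ring carbon C5 at the vinyl-halide oxidation level.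

Step 7
Reactants: 10 (4R)-1,1-dibromo-4,6-dimethyl-4-[(triethylsilyl)oxy]nona-1,8-dien-5-one
Product: 11 (4R)-1,1-dibromo-4,6-dimethyl-4-[(triethylsilyl)oxy]non-1-ene-5,8-dione
Conditions: PdCl2 (10 mol%), CuCl, O2 (1 atm), DMF/H2O 7:1, 23 °C
Reagents that add atoms: water O (oxygen of the new ketone; O2 is the terminal oxidant)
Why: Tsuji–Wacker oxidation converts the terminal alkene to the methyl ketone with Markovnikov selectivity, and the electron-poor 1,1-dibromoalkene should be spared because palladium is kept divalent by the copper/oxygen couple.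

Step 8
Reactants: 11 (4R)-1,1-dibromo-4,6-dimethyl-4-[(triethylsilyl)oxy]non-1-ene-5,8-dione
Product: 12 3-[(2R)-5,5-dibromo-2-[(triethylsilyl)oxy]pent-4-en-2-yl]-4-methylcyclopent-2-en-1-one (C4 epimer mixture)
Conditions: KOH (2% in MeOH), 40 °C
Reagents that add atoms: none
Why: Intramolecular aldol condensation of a 1,4-diketone has a single productive mode here (methyl-ketone enolate onto the hindered ketone, five-membered ring), giving the cyclopentenone in which C4 is the only γ-CH.

Step 9
Reactants: 12 3-[(2R)-5,5-dibromo-2-[(triethylsilyl)oxy]pent-4-en-2-yl]-4-methylcyclopent-2-en-1-one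
Product: 13 (4R,7aS)-7-bromo-4,7a-dimethyl-4-[(triethylsilyl)oxy]-1,4,5,7a-tetrahydro-2H-inden-2-one
Conditions: Pd2(dba)3 (5 mol%), P(t-Bu)3·HBF4 (12 mol%), Cs2CO3 (2.5 equiv), PhMe, 90 °C
Reagents that add atoms: none
Why: Proposed new method: carbonate deprotonates the γ-CH of the cyclopentenone (C4, the only γ-hydrogen because C8 is quaternary) to the extended dienolate, zerovalent palladium inserts reversibly into the C–Br bond cis to the chain, the dienolate displaces bromide on divalent palladium, and C–C reductive elimination at C4 from the seven-membered palladacycle forms the C4–C5 bond, while the second C–Br, now on a vinyl carbon next to the new quaternary center, is returned by reversible oxidative addition under P(t-Bu)3. The closest known reaction types are the palladium-catalysed γ-arylation of enone dienolates, the intramolecular palladium-catalysed alkenylation of ketone enolates by vinyl halides, and the mono-selective intramolecular couplings of 1,1-dibromoalkenes that leave a cyclic vinyl bromide. The six-membered ring is closed in a 6-(enolendo) sense with respect to the dienolate C9=C4 bond, and C9 stays sp2, so no ring-fusion stereocenter is at stake yet. The new quaternary center C4 is controlled by C8: the planar five-membered dienolate keeps C3 in its plane, so the C4 methyl becomes axial in the chair-like closing ring, and closure should take the face on which this methyl is syn-diaxial to the small silyloxy oxygen and not to the C8 methyl. The step needs attack at C4 (γ) and not at C1 (α), and reaction of only one bromine; the first rests on the conjugation-restoring γ-preference of palladium dienolates (α-attack would leave a deconjugated enone) and is the main uncertainty, the second on geometry, since only the bromine cis to the tether can reach C4 and the surviving bromide is shielded by the new quaternary carbon.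

Step 10
Reactants: 13 (4R,7aS)-7-bromo-4,7a-dimethyl-4-[(triethylsilyl)oxy]-1,4,5,7a-tetrahydro-2H-inden-2-one
Product: 14 {[(3aS,4R,7aS)-7-bromo-4,7a-dimethyl-4-[(triethylsilyl)oxy]-3a,4,5,7a-tetrahydro-1H-inden-2-yl]oxy}(dimethyl)phenylsilane
Conditions: Cu(OAc)2·H2O (5 mol%), 1,2-bis(diphenylphosphino)benzene (5 mol%), PhMe2SiH, PhMe, 23 °C
Reagents that add atoms: dimethylphenylsilane C[SiH](C)c1ccccc1
Why: Copper hydride-catalysed 1,4-hydrosilylation should deliver hydride to C9 from the face opposite the angular C4 methyl and the axial C8 silyloxy group, setting the trans ring fusion, and it traps the enolate regiospecifically as the C1=C2 silyl enol ether.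

Step 11
Reactants: 15 2,2-dimethylcyclohexan-1-one
Product: 16 6,6-dimethylcyclohex-2-en-1-one
Conditions: IBX (2.5 equiv), DMSO/PhMe 1:2, 70 °C
Reagents that add atoms: none
Why: IBX dehydrogenation of a ketone can place the double bond only on the single enolisable side.

Step 12
Reactants: 16 6,6-dimethylcyclohex-2-en-1-one
Product: 18 4-bromo-5,5-dimethylcyclohexa-1,3-diene-1-carbaldehyde, via bromodienyl iminium bromide 17 (not isolated)
Conditions: PBr3, DMF, CHCl3, 0→60 °C; then aq NaOAc
Reagents that add atoms: N,N-dimethylformamide CN(C)C=O; phosphorus tribromide BrP(Br)Br; water O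
Why: Vilsmeier–Haack–Arnold bromoformylation runs through the only possible dienol (the α'-carbon is quaternary), formylates its terminal γ-carbon as dienol ethers do, and converts the vinylogous amide carbonyl to the vinyl bromide, giving an achiral dienal.

Step 13
Reactants: 14 {[(3aS,4R,7aS)-7-bromo-4,7a-dimethyl-4-[(triethylsilyl)oxy]-3a,4,5,7a-tetrahydro-1H-inden-2-yl]oxy}(dimethyl)phenylsilane; 18 4-bromo-5,5-dimethylcyclohexa-1,3-diene-1-carbaldehyde
Product: 21 (3R,3aS,4R,7aS)-7-bromo-3-[(R)-(4-bromo-5,5-dimethylcyclohexa-1,3-dien-1-yl)(hydroxy)methyl]-4,7a-dimethyl-4-[(triethylsilyl)oxy]-1,3,3a,4,5,7a-hexahydro-2H-inden-2-one, via lithium enolate 19 (not isolated), via zirconium enolate 20 (not isolated)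
Conditions: MeLi, THF, 0 °C; Cp2ZrCl2, −78 °C; then 18, −78 °C; pH 7 buffer
Reagents that add atoms: none
Why: Zirconium-enolate aldol addition is syn-selective whatever the enolate geometry, and the aldehyde should approach C1 on the face opposite the angular methyl, so that C1 and Ca arise with the required configuration from an achiral aldehyde.

Step 14
Reactants: 21 the aldol adduct of step 13
Product: 22 (3R,3aS,4R,7aS)-7-bromo-3-[(R)-[(1R,6R)-4-bromo-3,3-dimethyl-7-oxabicyclo[4.1.0]hept-4-en-1-yl](hydroxy)methyl]-4,7a-dimethyl-4-[(triethylsilyl)oxy]-1,3,3a,4,5,7a-hexahydro-2H-inden-2-one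
Conditions: VO(acac)2 (5 mol%), t-BuOOH (decane), CH2Cl2, 0 °C
Reagents that add atoms: tert-butyl hydroperoxide CC(C)(C)OO
Why: Vanadium-catalysed hydroxyl-directed epoxidation oxidises only the C1'=C2' bond next to the carbinol and, because C1' carries a geminal ring CH2 (A(1,2) strain), should give the erythro epoxy alcohol, which fixes the configuration of the future tertiary carbinol C1' relative to Ca.

Step 15
Reactants: 22 the epoxy hydroxy ketone of step 14
Product: 24 (R)-[(1R,6R)-4-bromo-3,3-dimethyl-7-oxabicyclo[4.1.0]hept-4-en-1-yl][(2R,3S,3aS,4R,7aS)-7-bromo-2-hydroxy-4,7a-dimethyl-4-[(triethylsilyl)oxy]-2,3,3a,4,5,7a-hexahydro-1H-inden-3-yl]methanol, via diethylboron chelate 23 (not isolated)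
Conditions: Et2BOMe, THF/MeOH 4:1, −78 °C; NaBH4; MeOH evaporation
Reagents that add atoms: none
Why: Narasaka–Prasad reduction delivers external hydride to the boron chelate of the β-hydroxy ketone so as to give the 1,3-syn diol, which here is the C2 hydroxyl cis to the side chain (hydride on the face away from it).

Step 16
Reactants: 24 the epoxy diol of step 15
Product: 25 (1R)-4-bromo-1-[(R)-[(2R,3S,3aS,4R,7aS)-7-bromo-2-hydroxy-4,7a-dimethyl-4-[(triethylsilyl)oxy]-2,3,3a,4,5,7a-hexahydro-1H-inden-3-yl](hydroxy)methyl]-5,5-dimethylcyclohex-3-en-1-ol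
Conditions: LiEt3BH (4 equiv), THF, 0→23 °C
Reagents that add atoms: none
Why: Triethylborohydride opens the epoxide by SN2 attack at its secondary, allylically activated carbon C2' and not at the quaternary C1', leaving the tertiary alcohol with its configuration.

Step 17
Reactants: 25 the triol of step 16
Product: 26 (1R)-4-bromo-1-[(R)-[(2R,3R,3aS,4R,7aS)-7-bromo-4,7a-dimethyl-2,4-bis[(triethylsilyl)oxy]-2,3,3a,4,5,7a-hexahydro-1H-inden-3-yl](hydroxy)methyl]-5,5-dimethylcyclohex-3-en-1-ol
Conditions: Et3SiCl (1.1 equiv), imidazole, DMF, −20 °C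
Reagents that add atoms: chlorotriethylsilane CC[Si](Cl)(CC)CC
Why: Silylation with a silyl chloride discriminates sterically, so the cyclopentanol at C2 should react while the Ca carbinol next to a quaternary carbon and the tertiary alcohol do not.

Step 18
Reactants: 26 the C2 silyl ether of step 17
Product: 27 (R)-[(1R)-4-bromo-1-hydroxy-5,5-dimethylcyclohex-3-en-1-yl][(2R,3R,3aS,4R,7aS)-7-bromo-4,7a-dimethyl-2,4-bis[(triethylsilyl)oxy]-2,3,3a,4,5,7a-hexahydro-1H-inden-3-yl]methyl acetate
Conditions: Ac2O, Et3N, DMAP (cat.), CH2Cl2, 23 °C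
Reagents that add atoms: acetic anhydride CC(=O)OC(C)=O
Why: DMAP-catalysed acetylation now finds a single acylable hydroxyl at Ca, since the tertiary alcohol is inert under these conditions and no ketone remains that could trigger β-elimination.

Step 19
Reactants: 27 the acetate of step 18
Product: 28 (R)-[(1R,4S)-4-bromo-1-hydroxy-3,3-dimethylcyclohexyl][(2R,3R,3aS,4R,7S,7aS)-7-bromo-4,7a-dimethyl-2,4-bis[(triethylsilyl)oxy]octahydro-1H-inden-3-yl]methyl acetate
Conditions: Mn(dpm)3 (20 mol%), PhSiH3, t-BuOOH, i-PrOH, 22 °C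
Reagents that add atoms: none
Why: Manganese-hydride hydrogen-atom-transfer hydrogenation reduces haloalkenes without hydrodehalogenation; hydrogen adds first to the CH terminus, and each α-bromo radical, held on a chair-locked ring, should take the second hydrogen axially, anti to the axial methyl on the neighbouring quaternary carbon, so both bromines end equatorial (C5 and C4').

Step 20
Reactants: 28 the bis-silyl ether of step 19
Product: 29 (R)-[(1R,4S)-4-bromo-1-hydroxy-3,3-dimethylcyclohexyl][(2R,3S,3aS,4R,7S,7aS)-7-bromo-2,4-dihydroxy-4,7a-dimethyloctahydro-1H-inden-3-yl]methyl acetate (CNP0166243.1)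
Conditions: HF·pyridine, pyridine, THF, 0→23 °C
Reagents that add atoms: none
Why: Fluoride-mediated desilylation with buffered HF·pyridine removes the secondary and the tertiary triethylsilyl ether without touching the acetate or the alkyl bromides.

**Compound list**

1 | (R)-citramalic acid | C[C@@](O)(CC(=O)O)C(=O)O | starting material
2 | 2-[(4R)-2,2,4-trimethyl-5-oxo-1,3-dioxolan-4-yl]acetic acid | C[C@]1(CC(=O)O)OC(C)(C)OC1=O | intermediate
3 | (5R)-5-(2-hydroxyethyl)-2,2,5-trimethyl-1,3-dioxolan-4-one | C[C@]1(CCO)OC(C)(C)OC1=O | intermediate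
4 | (3R)-3-hydroxy-3-methyloxolan-2-one | C[C@@]1(O)CCOC1=O | intermediate
5 | (3R)-3-methyl-3-[(triethylsilyl)oxy]oxolan-2-one | C[C@@]1(O[Si](CC)(CC)CC)CCOC1=O | intermediate
6 | 4-bromopent-1-ene (racemic) | C=CCC(C)Br | starting material
7 | pent-4-en-2-ylmagnesium bromide | C=CCC(C)[Mg]Br | intermediate
8 | (3R)-1-hydroxy-3,5-dimethyl-3-[(triethylsilyl)oxy]oct-7-en-4-one (C5 epimers) | C[C@@](O[Si](CC)(CC)CC)(CCO)C(=O)C(C)CC=C | intermediate
9 | (3R)-3,5-dimethyl-4-oxo-3-[(triethylsilyl)oxy]oct-7-enal (C5 epimers) | C[C@@](O[Si](CC)(CC)CC)(CC=O)C(=O)C(C)CC=C | intermediate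
10 | (4R)-1,1-dibromo-4,6-dimethyl-4-[(triethylsilyl)oxy]nona-1,8-dien-5-one (C6 epimers) | C[C@@](O[Si](CC)(CC)CC)(CC=C(Br)Br)C(=O)C(C)CC=C | intermediate
11 | (4R)-1,1-dibromo-4,6-dimethyl-4-[(triethylsilyl)oxy]non-1-ene-5,8-dione (C6 epimers) | C[C@@](O[Si](CC)(CC)CC)(CC=C(Br)Br)C(=O)C(C)CC(C)=O | intermediate
12 | 3-[(2R)-5,5-dibromo-2-[(triethylsilyl)oxy]pent-4-en-2-yl]-4-methylcyclopent-2-en-1-one (C4 epimers) | C[C@@](O[Si](CC)(CC)CC)(CC=C(Br)Br)C1=CC(=O)CC1C | intermediate
13 | (4R,7aS)-7-bromo-4,7a-dimethyl-4-[(triethylsilyl)oxy]-1,4,5,7a-tetrahydro-2H-inden-2-one | O=C1C[C@]2(C)C(Br)=CC[C@@](C)(O[Si](CC)(CC)CC)C2=C1 | intermediate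
14 | {[(3aS,4R,7aS)-7-bromo-4,7a-dimethyl-4-[(triethylsilyl)oxy]-3a,4,5,7a-tetrahydro-1H-inden-2-yl]oxy}(dimethyl)phenylsilane | C1=C(O[Si](C)(C)c3ccccc3)C[C@]2(C)C(Br)=CC[C@@](C)(O[Si](CC)(CC)CC)[C@@H]12 | intermediate
15 | 2,2-dimethylcyclohexan-1-one | CC1(C)CCCCC1=O | starting material
16 | 6,6-dimethylcyclohex-2-en-1-one | CC1(C)CCC=CC1=O | intermediate
17 | N-[(4-bromo-5,5-dimethylcyclohexa-1,3-dien-1-yl)methylidene]-N-methylmethanaminium bromide | C[N+](C)=CC1=CC=C(Br)C(C)(C)C1.[Br-] | intermediate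
18 | 4-bromo-5,5-dimethylcyclohexa-1,3-diene-1-carbaldehyde | O=CC1=CC=C(Br)C(C)(C)C1 | intermediate
19 | lithium (3aS,4R,7aS)-7-bromo-4,7a-dimethyl-4-[(triethylsilyl)oxy]-3a,4,5,7a-tetrahydro-1H-inden-2-olate | C1=C(O[Li])C[C@]2(C)C(Br)=CC[C@@](C)(O[Si](CC)(CC)CC)[C@@H]12 | intermediate
20 | chlorobis(cyclopentadienyl)zirconium enolate of the same ketone | C1=C(O[Zr](Cl)(C3C=CC=C3)C3C=CC=C3)C[C@]2(C)C(Br)=CC[C@@](C)(O[Si](CC)(CC)CC)[C@@H]12 | intermediate
21 | (3R,3aS,4R,7aS)-7-bromo-3-[(R)-(4-bromo-5,5-dimethylcyclohexa-1,3-dien-1-yl)(hydroxy)methyl]-4,7a-dimethyl-4-[(triethylsilyl)oxy]-1,3,3a,4,5,7a-hexahydro-2H-inden-2-one | O[C@H]([C@@H]1C(=O)C[C@]2(C)C(Br)=CC[C@@](C)(O[Si](CC)(CC)CC)[C@@H]12)C1=CC=C(Br)C(C)(C)C1 | intermediate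
22 | (3R,3aS,4R,7aS)-7-bromo-3-[(R)-[(1R,6R)-4-bromo-3,3-dimethyl-7-oxabicyclo[4.1.0]hept-4-en-1-yl](hydroxy)methyl]-4,7a-dimethyl-4-[(triethylsilyl)oxy]-1,3,3a,4,5,7a-hexahydro-2H-inden-2-one | O[C@H]([C@@H]1C(=O)C[C@]2(C)C(Br)=CC[C@@](C)(O[Si](CC)(CC)CC)[C@@H]12)[C@@]1(O2)[C@H]2C=C(Br)C(C)(C)C1 | intermediate
23 | O-diethylboryl chelate of 22 | CCB(CC)O[C@H]([C@@H]1C(=O)C[C@]2(C)C(Br)=CC[C@@](C)(O[Si](CC)(CC)CC)[C@@H]12)[C@@]1(O2)[C@H]2C=C(Br)C(C)(C)C1 | intermediate
24 | (R)-[(1R,6R)-4-bromo-3,3-dimethyl-7-oxabicyclo[4.1.0]hept-4-en-1-yl][(2R,3S,3aS,4R,7aS)-7-bromo-2-hydroxy-4,7a-dimethyl-4-[(triethylsilyl)oxy]-2,3,3a,4,5,7a-hexahydro-1H-inden-3-yl]methanol | O[C@H]([C@@H]1[C@H](O)C[C@]2(C)C(Br)=CC[C@@](C)(O[Si](CC)(CC)CC)[C@@H]12)[C@@]1(O2)[C@H]2C=C(Br)C(C)(C)C1 | intermediate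
25 | (1R)-4-bromo-1-[(R)-[(2R,3S,3aS,4R,7aS)-7-bromo-2-hydroxy-4,7a-dimethyl-4-[(triethylsilyl)oxy]-2,3,3a,4,5,7a-hexahydro-1H-inden-3-yl](hydroxy)methyl]-5,5-dimethylcyclohex-3-en-1-ol | O[C@H]([C@@H]1[C@H](O)C[C@]2(C)C(Br)=CC[C@@](C)(O[Si](CC)(CC)CC)[C@@H]12)[C@@]1(O)CC=C(Br)C(C)(C)C1 | intermediate
26 | (1R)-4-bromo-1-[(R)-[(2R,3R,3aS,4R,7aS)-7-bromo-4,7a-dimethyl-2,4-bis[(triethylsilyl)oxy]-2,3,3a,4,5,7a-hexahydro-1H-inden-3-yl](hydroxy)methyl]-5,5-dimethylcyclohex-3-en-1-ol | O[C@H]([C@@H]1[C@H](O[Si](CC)(CC)CC)C[C@]2(C)C(Br)=CC[C@@](C)(O[Si](CC)(CC)CC)[C@@H]12)[C@@]1(O)CC=C(Br)C(C)(C)C1 | intermediate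
27 | (R)-[(1R)-4-bromo-1-hydroxy-5,5-dimethylcyclohex-3-en-1-yl][(2R,3R,3aS,4R,7aS)-7-bromo-4,7a-dimethyl-2,4-bis[(triethylsilyl)oxy]-2,3,3a,4,5,7a-hexahydro-1H-inden-3-yl]methyl acetate | CC(=O)O[C@H]([C@@H]1[C@H](O[Si](CC)(CC)CC)C[C@]2(C)C(Br)=CC[C@@](C)(O[Si](CC)(CC)CC)[C@@H]12)[C@@]1(O)CC=C(Br)C(C)(C)C1 | intermediate
28 | (R)-[(1R,4S)-4-bromo-1-hydroxy-3,3-dimethylcyclohexyl][(2R,3R,3aS,4R,7S,7aS)-7-bromo-4,7a-dimethyl-2,4-bis[(triethylsilyl)oxy]octahydro-1H-inden-3-yl]methyl acetate | CC(=O)O[C@H]([C@@H]1[C@H](O[Si](CC)(CC)CC)C[C@]2(C)[C@@H](Br)CC[C@@](C)(O[Si](CC)(CC)CC)[C@@H]12)[C@@]1(O)CC[C@H](Br)C(C)(C)C1 | intermediate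
29 | (R)-[(1R,4S)-4-bromo-1-hydroxy-3,3-dimethylcyclohexyl][(2R,3S,3aS,4R,7S,7aS)-7-bromo-2,4-dihydroxy-4,7a-dimethyloctahydro-1H-inden-3-yl]methyl acetate | CC(=O)O[C@H]([C@@H]1[C@H](O)C[C@]2(C)[C@@H](Br)CC[C@@](C)(O)[C@@H]12)[C@@]1(O)CC[C@H](Br)C(C)(C)C1 | target

**Step count**

Total: 20 steps. Longest linear sequence: 18 steps (steps 1–10 and 13–20, from (R)-citramalic acid); ring C is made in 2 steps (11–12).

**Steps most likely to fail**

Step 9 (proposed new method). What may go wrong: coupling at the α-carbon C1 instead of the γ-carbon C4 (the less hindered site, same ring size), base-induced loss of HBr from the dibromoalkene, or erosion of facial selectivity at the new quaternary carbon. The fallback closes the same C4–C5 bond by a Lewis-acid vinylogous Mukaiyama aldol, a known γ-selective reaction of 2-silyloxydienes, and introduces the bromine afterwards. It sets out from aldehyde 9. Tsuji–Wacker oxidation (PdCl2, CuCl, O2, DMF/H2O) should give (3R)-3,5-dimethyl-4,7-dioxo-3-[(triethylsilyl)oxy]octanal F1. Aldehyde-selective Wittig methoxymethylenation (Ph3P=CHOMe from the phosphonium chloride and KHMDS, THF, −78 °C) should give the enol ether (6R)-9-methoxy-4,6-dimethyl-6-[(triethylsilyl)oxy]non-8-ene-2,5-dione F2. KOH in MeOH should close the cyclopentenone 3-[(2R)-5-methoxy-2-[(triethylsilyl)oxy]pent-4-en-2-yl]-4-methylcyclopent-2-en-1-one F3. Oxalic acid in wet THF should unmask (4R)-4-(5-methyl-3-oxocyclopent-1-en-1-yl)-4-[(triethylsilyl)oxy]pentanal F4. Me3SiOTf and Et3N in CH2Cl2 at −78 °C should form the trimethylsilyl dienol ether (4R)-4-{2-methyl-4-[(trimethylsilyl)oxy]cyclopenta-1,4-dien-1-yl}-4-[(triethylsilyl)oxy]pentanal F5 in the flask. The same silyl triflate then promotes attack of its γ-carbon on the aldehyde (same chair argument as in step 9) to give, after dilute acid, (4R,7aS)-7-hydroxy-4,7a-dimethyl-4-[(triethylsilyl)oxy]-1,4,5,6,7,7a-hexahydro-2H-inden-2-one F6. Dess–Martin oxidation should give (4R,7aS)-4,7a-dimethyl-4-[(triethylsilyl)oxy]-4,5,6,7a-tetrahydro-1H-indene-2,7-dione F7. KHMDS and PhNTf2 at −78 °C (deprotonation at the unhindered C6) should give (4R,7aS)-4,7a-dimethyl-2-oxo-4-[(triethylsilyl)oxy]-2,4,5,7a-tetrahydro-1H-inden-7-yl trifluoromethanesulfonate F8. Triflate-to-bromide exchange ([Cp*Ru(MeCN)3]OTf cat., LiBr, 1,3-dimethyl-2-imidazolidinone, 100 °C) comes back to the route at 13.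

Step 13. What may go wrong: erosion of the syn/anti ratio at Ca, retro-aldol, or ionisation of the dienylic carbinol on work-up. The fallback gives up the metal-templated enolate for a fluoride-triggered silyl-transfer aldol through a metal-free enolate and an open transition state, which is syn-selective whatever the enol ether geometry and delivers the carbinol already capped. It sets out from 14 (with 18): tris(dimethylamino)sulfonium difluorotrimethylsilicate (10 mol%), THF, −78 °C, should give (3R,3aS,4R,7aS)-7-bromo-3-[(R)-(4-bromo-5,5-dimethylcyclohexa-1,3-dien-1-yl){[dimethyl(phenyl)silyl]oxy}methyl]-4,7a-dimethyl-4-[(triethylsilyl)oxy]-1,3,3a,4,5,7a-hexahydro-2H-inden-2-one F9. Citric acid in MeOH at 0 °C then cleaves the labile secondary silyl ether and comes back to the route at 21.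

Step 19. What may go wrong: hydrodebromination, incomplete reduction of the more hindered of the two vinyl bromides, or hydrogen delivery to the wrong face of an α-bromo radical. The fallback replaces radical hydrogen-atom transfer by heterogeneous syn-hydrogenation: 5% Rh/Al2O3, H2 (3 atm), EtOAc, K2CO3, 23 °C. Both hydrogens are then added from the less hindered face of each alkene (anti to the axial methyl on the neighbouring quaternary carbon), and rhodium is less prone to C–Br hydrogenolysis than palladium. It sets out from 27 and comes back at 28 without any new compound.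

**Further compounds**

F1 | step 9 | (3R)-3,5-dimethyl-4,7-dioxo-3-[(triethylsilyl)oxy]octanal | C[C@@](O[Si](CC)(CC)CC)(CC=O)C(=O)C(C)CC(C)=O
F2 | step 9 | (6R)-9-methoxy-4,6-dimethyl-6-[(triethylsilyl)oxy]non-8-ene-2,5-dione | C[C@@](O[Si](CC)(CC)CC)(CC=COC)C(=O)C(C)CC(C)=O
F3 | step 9 | 3-[(2R)-5-methoxy-2-[(triethylsilyl)oxy]pent-4-en-2-yl]-4-methylcyclopent-2-en-1-one | C[C@@](O[Si](CC)(CC)CC)(CC=COC)C1=CC(=O)CC1C
F4 | step 9 | (4R)-4-(5-methyl-3-oxocyclopent-1-en-1-yl)-4-[(triethylsilyl)oxy]pentanal | C[C@@](O[Si](CC)(CC)CC)(CCC=O)C1=CC(=O)CC1C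
F5 | step 9 | (4R)-4-{2-methyl-4-[(trimethylsilyl)oxy]cyclopenta-1,4-dien-1-yl}-4-[(triethylsilyl)oxy]pentanal | C[C@@](O[Si](CC)(CC)CC)(CCC=O)C1=C(C)CC(O[Si](C)(C)C)=C1
F6 | step 9 | (4R,7aS)-7-hydroxy-4,7a-dimethyl-4-[(triethylsilyl)oxy]-1,4,5,6,7,7a-hexahydro-2H-inden-2-one | O=C1C[C@]2(C)C(O)CC[C@@](C)(O[Si](CC)(CC)CC)C2=C1
F7 | step 9 | (4R,7aS)-4,7a-dimethyl-4-[(triethylsilyl)oxy]-4,5,6,7a-tetrahydro-1H-indene-2,7-dione | O=C1C[C@]2(C)C(=O)CC[C@@](C)(O[Si](CC)(CC)CC)C2=C1
F8 | step 9 | (4R,7aS)-4,7a-dimethyl-2-oxo-4-[(triethylsilyl)oxy]-2,4,5,7a-tetrahydro-1H-inden-7-yl trifluoromethanesulfonate | O=C1C[C@]2(C)C(OS(=O)(=O)C(F)(F)F)=CC[C@@](C)(O[Si](CC)(CC)CC)C2=C1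
F9 | step 13 | (3R,3aS,4R,7aS)-7-bromo-3-[(R)-(4-bromo-5,5-dimethylcyclohexa-1,3-dien-1-yl){[dimethyl(phenyl)silyl]oxy}methyl]-4,7a-dimethyl-4-[(triethylsilyl)oxy]-1,3,3a,4,5,7a-hexahydro-2H-inden-2-one | C[Si](C)(c1ccccc1)O[C@H]([C@@H]1C(=O)C[C@]2(C)C(Br)=CC[C@@](C)(O[Si](CC)(CC)CC)[C@@H]12)C1=CC=C(Br)C(C)(C)C1
F0 | step 19 | none | none
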